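## Retrosynthetic overview

1. Numbering follows the tetralin (lignan) skeleton: C1 carries the pendant guaiacyl ring, C2 and C3 the CH2OH groups, C4 is the ring CH2; ring A is C4a/C5–C8/C8a (6-OMe, 7-OH, 8-OH) and ring B is C1–C4/C4a/C8a. Target 10 ⇐ diol 9 (hydroxyl-directed hydrogenation of C3=C4, sets C3) ⇐ diester 8 (ester reduction).
2. Key disconnection: ring B of 8 is opened at C4–C4a and C2–C3. This gives α-bromo dihydrocoumarin 4 (ring A, the C8–O–C(=O)–C2 lactone ring, the pendant ring and the C1 stereocentre) and methyl (E)-3-methoxyacrylate 5 (C3, C4 and the carboxyl carbon on C3).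
3. Enabling feature: the free C7 hydroxyl of ring A has both ortho carbons (C6, C8) oxygen-substituted and C4a as its para carbon, so as a phenoxide it makes C4a the one arene carbon that can close ring B. The lactone carbonyl on C2 makes C2 a radical site that bonds to C3, and the lactone ring, which cannot coexist with ring B, is opened in the same flask.
4. 4 ⇐ dihydrocoumarin 3 (α-bromination) ⇐ coumarin 1 + boronic acid 2 (rhodium-catalysed asymmetric 1,4-arylation, sets C1).
5. Ring order: ring A and the lactone ring are bought in 1, the pendant ring is attached in step 1, and ring B is formed (lactone ring opened) in step 3; no protecting groups are used.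

Key step: step 3

Assumption: 8-hydroxy-7-methoxycoumarin 1 (daphnetin 7-methyl ether) is taken as purchasable; in the chroman-2-one names, C4, C3 and the ring oxygen are C1, C2 and O8 of the target numbering.

## Route

Step 1
Reactants: 1 8-hydroxy-7-methoxycoumarin; 2 (4-hydroxy-3-methoxyphenyl)boronic acid
Product: 3 (S)-8-hydroxy-4-(4-hydroxy-3-methoxyphenyl)-7-methoxychroman-2-one
Conditions: Rh(acac)(C2H4)2 (3 mol %), (S)-SEGPHOS (3.3 mol %), 2 (4 equiv), dioxane/H2O 10:1, 60 °C
Reagents that add atoms: none
Why: Hayashi–Miyaura reaction (rhodium-catalysed asymmetric 1,4-addition of an arylboronic acid to a coumarin): the aryl–rhodium species held by the C2-symmetric bisphosphine should add to one face of the lactone C4, which sets C1 as S (ligand enantiomer assigned by analogy with the established sense of this addition), and the free phenols should be tolerated in the aqueous medium.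

Step 2
Reactants: 3 (S)-8-hydroxy-4-(4-hydroxy-3-methoxyphenyl)-7-methoxychroman-2-one
Product: 4 (4S)-3-bromo-8-hydroxy-4-(4-hydroxy-3-methoxyphenyl)-7-methoxychroman-2-one (both C3 epimers, mainly 3,4-trans)
Conditions: LiN(SiMe3)2 (3.3 equiv), THF, −78 °C; then added to BrCl2C–CCl2Br (1.1 equiv), THF, −78 °C; 1 M HCl
Reagents that add atoms: 1,2-dibromo-1,1,2,2-tetrachloroethane, BrC(Cl)(Cl)C(Cl)(Cl)Br
Why: Base-mediated α-bromination of a lactone with a halophilic bromine donor: after the two phenols are deprotonated (lithium phenoxides should be inert to the donor at −78 °C), the third equivalent of base removes the C2 proton and bromine is transferred to C2, whose configuration is of no consequence because it becomes a planar radical in step 3.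

Step 3
Reactants: 4 (4S)-3-bromo-8-hydroxy-4-(4-hydroxy-3-methoxyphenyl)-7-methoxychroman-2-one; 5 methyl (E)-3-methoxyacrylate
Product: 8 dimethyl (1S,2R)-7,8-dihydroxy-1-(4-hydroxy-3-methoxyphenyl)-6-methoxy-1,2-dihydronaphthalene-2,3-dicarboxylate, via methoxyacrylate lactone 6 (not isolated), via ring-opened succinate 7 (not isolated)
Conditions: 5 (4 equiv), Ir(ppy)3 (1 mol %), 2,6-lutidine (1.5 equiv), MeCN, blue LEDs (450 nm), 25 °C, argon; then NaOMe (6 equiv), MeOH, 50 °C, same flask; AcOH
Reagents that add atoms: sodium methoxide, C[O-].[Na+]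
Why: Proposed new method: photoexcited Ir(ppy)3 reduces the C2–Br bond of 4, the electrophilic lactone α-radical adds to the electron-rich α-carbon (C3) of the push–pull alkene 5, the resulting α-methoxy radical at C4 is oxidised by the tetravalent iridium to an oxocarbenium ion and lutidine removes the C3 proton to give 6 (C2–C3 made); methoxide then opens the lactone to 7, the C7 phenoxide of ring A attacks C4 of the β-methoxyacrylate through C4a (C4–C4a made), and rearomatisation with E1cB loss of methoxide leaves the C3=C4 double bond. The closest known reaction types are the visible-light radical–polar crossover alkylation of enol ethers and β-alkoxyacrylates by α-bromocarbonyl compounds and the base-mediated para C-alkylation of phenoxides by Michael acceptors and alkoxymethylene esters; running them in sequence in one flask to annulate a ring is the new element. Ring B closes by a 6-endo-trig conjugate addition–elimination, which can only happen after the lactone ring has opened, because a C2 carboxyl tied to O8 cannot span ring B. C1 is not touched, C3 is planar in the product and C2, scrambled at the radical stage, is equilibrated by methoxide to the 1,2-trans (diaxial) arrangement, which avoids both the peri contact of the C1 aryl with O8 and the eclipsing of the C2 and C3 esters. The step needs radical attack at C3 rather than C4 of 5 and arene closure at C4a of ring A rather than on the pendant ring: the methoxy donor on C4 secures the first by polarity matching, and the second follows because C4a is para to the C7 phenoxide (ortho carbons C6 and C8 blocked by oxygen) whereas the carbons ortho to C1 on the pendant ring are meta to its own phenoxide. O-Alkylation through O8 (seven-membered ring) and ipso attack (non-aromatic spirodienone) are reversible under methoxide, so the aromatic ring B product should be the sink.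

Step 4
Reactants: 8 dimethyl (1S,2R)-7,8-dihydroxy-1-(4-hydroxy-3-methoxyphenyl)-6-methoxy-1,2-dihydronaphthalene-2,3-dicarboxylate
Product: 9 [(1S,2R)-7,8-dihydroxy-1-(4-hydroxy-3-methoxyphenyl)-6-methoxy-1,2-dihydronaphthalene-2,3-diyl]dimethanol
Conditions: i-Bu2AlH (10 equiv), THF, −78 to 0 °C; aq. KNaC4H4O6 (potassium sodium tartrate)
Reagents that add atoms: none
Why: Ester reduction with a dialkylaluminium hydride: the saturated C2 ester and, by 1,2-reduction, the conjugated C3 ester should both go to primary alcohols at low temperature, while C3=C4 and the C1 and C2 stereocentres are not affected (no base is present to epimerise them) and the excess hydride covers the three phenols.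

Step 5
Reactants: 9 [(1S,2R)-7,8-dihydroxy-1-(4-hydroxy-3-methoxyphenyl)-6-methoxy-1,2-dihydronaphthalene-2,3-diyl]dimethanol
Product: 10 (1S,2R,3R)-1-(4-hydroxy-3-methoxyphenyl)-2,3-bis(hydroxymethyl)-6-methoxy-1,2,3,4-tetrahydronaphthalene-7,8-diol (CNP0219328.1)
Conditions: [Ir(cod)(PCy3)(py)]PF6 (10 mol %), H2 (3 atm), CH2Cl2/THF 5:1, 25 °C
Reagents that add atoms: none
Why: Hydroxyl-directed homogeneous hydrogenation with a cationic iridium catalyst: the C2 hydroxymethyl group (assisted by the allylic C3 hydroxymethyl) binds the metal and should deliver H2 to the face of C3=C4 on which it sits, so the new C3–H is cis to C2–CH2OH and the C3 hydroxymethyl ends trans to it and cis to the C1 aryl, which is the 3R centre of the target.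

## Compound list

1 | 8-hydroxy-7-methoxycoumarin (8-hydroxy-7-methoxy-2H-chromen-2-one) | COc1ccc2ccc(=O)oc2c1O | starting material
2 | (4-hydroxy-3-methoxyphenyl)boronic acid | COc1cc(B(O)O)ccc1O | starting material
3 | (S)-8-hydroxy-4-(4-hydroxy-3-methoxyphenyl)-7-methoxychroman-2-one | O=C1C[C@@H](c2ccc(O)c(OC)c2)c2ccc(OC)c(O)c2O1 | intermediate
4 | (4S)-3-bromo-8-hydroxy-4-(4-hydroxy-3-methoxyphenyl)-7-methoxychroman-2-one (both C3 epimers, mainly 3,4-trans) | O=C1C(Br)[C@@H](c2ccc(O)c(OC)c2)c2ccc(OC)c(O)c2O1 | intermediate
5 | methyl (E)-3-methoxyacrylate | CO/C=C/C(=O)OC | starting material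
6 | methyl 2-[(4S)-8-hydroxy-4-(4-hydroxy-3-methoxyphenyl)-7-methoxy-2-oxochroman-3-yl]-3-methoxyprop-2-enoate (C3 epimers and alkene isomers; formed in the flask in step 3) | O=C1C(C(=COC)C(=O)OC)[C@@H](c2ccc(O)c(OC)c2)c2ccc(OC)c(O)c2O1 | intermediate
7 | dimethyl 2-[(S)-(2,3-dihydroxy-4-methoxyphenyl)(4-hydroxy-3-methoxyphenyl)methyl]-3-(methoxymethylidene)butanedioate (C2 epimers, present as its sodium phenoxide; formed in the flask in step 3) | COC=C(C(=O)OC)C(C(=O)OC)[C@@H](c1ccc(O)c(OC)c1)c1ccc(OC)c(O)c1O | intermediate
8 | dimethyl (1S,2R)-7,8-dihydroxy-1-(4-hydroxy-3-methoxyphenyl)-6-methoxy-1,2-dihydronaphthalene-2,3-dicarboxylate | COC(=O)[C@@H]1[C@@H](c3ccc(O)c(OC)c3)c2c(O)c(O)c(OC)cc2C=C1C(=O)OC | intermediate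
9 | [(1S,2R)-7,8-dihydroxy-1-(4-hydroxy-3-methoxyphenyl)-6-methoxy-1,2-dihydronaphthalene-2,3-diyl]dimethanol | OC[C@@H]1[C@@H](c3ccc(O)c(OC)c3)c2c(O)c(O)c(OC)cc2C=C1CO | intermediate
10 | (1S,2R,3R)-1-(4-hydroxy-3-methoxyphenyl)-2,3-bis(hydroxymethyl)-6-methoxy-1,2,3,4-tetrahydronaphthalene-7,8-diol | COc1cc([C@H]2c3c(cc(OC)c(O)c3O)C[C@@H](CO)[C@@H]2CO)ccc1O | target

## Step count and risks

Total steps: 5. Longest linear sequence: 5 (1 → 3 → 4 → 8 → 9 → 10).

Steps most likely to fail:

Step 3 (proposed new method). In the light stage, hydrogen-atom transfer from the free phenols may quench the C2 radical (simple debromination), or the radical may attack the wrong alkene carbon. In the methoxide stage, O-cyclisation, air oxidation to the naphthalene, or double-bond migration with erosion at C1 may outrun the para C-cyclisation. A fallback built only from known reactions sets out from 1 and 2 and comes back at 8. Pivaloylation of 2 (PivCl, Et3N) would give [3-methoxy-4-(pivaloyloxy)phenyl]boronic acid F1. The rhodium-catalysed addition of step 1, applied to 1 and this acid, would give (S)-8-hydroxy-7-methoxy-4-[3-methoxy-4-(pivaloyloxy)phenyl]chroman-2-one F2. Alkylation of the lactone with LiN(SiMe3)2 and methyl bromoacetate, anti to the aryl group, would give methyl 2-[(3R,4S)-8-hydroxy-7-methoxy-4-[3-methoxy-4-(pivaloyloxy)phenyl]-2-oxochroman-3-yl]acetate F3. Claisen formylation of the acetate CH2 (LiN(SiMe3)2, 2,2,2-trifluoroethyl formate) would give methyl 3-hydroxy-2-[(3S,4S)-8-hydroxy-7-methoxy-4-[3-methoxy-4-(pivaloyloxy)phenyl]-2-oxochroman-3-yl]prop-2-enoate F4. HCl in MeOH at 60 °C would open the lactone and effect the classical Friedel–Crafts cyclodehydration of the formyl carbon onto C4a, the electron-poor pivalate keeping the pendant ring from competing, to give dimethyl (1S,2S)-7,8-dihydroxy-6-methoxy-1-[3-methoxy-4-(pivaloyloxy)phenyl]-1,2-dihydronaphthalene-2,3-dicarboxylate F5. NaOMe in MeOH would then remove the pivalate and epimerise C2, giving 8.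

Step 5. The catalyst may be deactivated through chelation by the catechol, the allylic alcohol may isomerise to an aldehyde, or facial control may be incomplete. The fallback replaces directed delivery by thermodynamic control; it sets out from 8 and comes back at 10. Hydrogenation of 8 over Pd/C (H2, MeOH) should add hydrogen anti to the pseudo-axial C2 ester and give dimethyl (1S,2R,3S)-7,8-dihydroxy-1-(4-hydroxy-3-methoxyphenyl)-6-methoxy-1,2,3,4-tetrahydronaphthalene-2,3-dicarboxylate F6. Equilibration with NaOMe in MeOH under argon should move the C3 ester to the trans position, giving dimethyl (1S,2R,3R)-7,8-dihydroxy-1-(4-hydroxy-3-methoxyphenyl)-6-methoxy-1,2,3,4-tetrahydronaphthalene-2,3-dicarboxylate F7. Whether the all-trans isomer is the equilibrium product with a C8 oxygen in the peri position is uncertain and would have to be checked. Reduction with LiAlH4 in THF would give 10.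

Step 1. Conjugate addition to the electron-rich, unprotected coumarin may be slow, so that protodeboronation of the electron-rich boronic acid wins. The fallback separates C–C bond formation from the setting of C1; it sets out from 1 and 2 and comes back at 3. An oxidative Heck arylation (Pd(OAc)2, 1,10-phenanthroline, O2, DMF) should give 8-hydroxy-4-(4-hydroxy-3-methoxyphenyl)-7-methoxycoumarin F8. Copper hydride-catalysed asymmetric conjugate reduction (CuCl, NaOt-Bu, the appropriate enantiomer of DTBM-SEGPHOS, polymethylhydrosiloxane, t-BuOH, toluene) would then give 3.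

## Further compounds

F1 | step 3 | [3-methoxy-4-(pivaloyloxy)phenyl]boronic acid | COc1cc(B(O)O)ccc1OC(=O)C(C)(C)C
F2 | step 3 | (S)-8-hydroxy-7-methoxy-4-[3-methoxy-4-(pivaloyloxy)phenyl]chroman-2-one | O=C1C[C@@H](c2ccc(OC(=O)C(C)(C)C)c(OC)c2)c2ccc(OC)c(O)c2O1
F3 | step 3 | methyl 2-[(3R,4S)-8-hydroxy-7-methoxy-4-[3-methoxy-4-(pivaloyloxy)phenyl]-2-oxochroman-3-yl]acetate | O=C1[C@H](CC(=O)OC)[C@@H](c2ccc(OC(=O)C(C)(C)C)c(OC)c2)c2ccc(OC)c(O)c2O1
F4 | step 3 | methyl 3-hydroxy-2-[(3S,4S)-8-hydroxy-7-methoxy-4-[3-methoxy-4-(pivaloyloxy)phenyl]-2-oxochroman-3-yl]prop-2-enoate | O=C1[C@H](C(=CO)C(=O)OC)[C@@H](c2ccc(OC(=O)C(C)(C)C)c(OC)c2)c2ccc(OC)c(O)c2O1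
F5 | step 3 | dimethyl (1S,2S)-7,8-dihydroxy-6-methoxy-1-[3-methoxy-4-(pivaloyloxy)phenyl]-1,2-dihydronaphthalene-2,3-dicarboxylate | COC(=O)[C@H]1[C@@H](c3ccc(OC(=O)C(C)(C)C)c(OC)c3)c2c(O)c(O)c(OC)cc2C=C1C(=O)OC
F6 | step 5 | dimethyl (1S,2R,3S)-7,8-dihydroxy-1-(4-hydroxy-3-methoxyphenyl)-6-methoxy-1,2,3,4-tetrahydronaphthalene-2,3-dicarboxylate | COc1cc([C@H]2c3c(cc(OC)c(O)c3O)C[C@H](C(=O)OC)[C@@H]2C(=O)OC)ccc1O
F7 | step 5 | dimethyl (1S,2R,3R)-7,8-dihydroxy-1-(4-hydroxy-3-methoxyphenyl)-6-methoxy-1,2,3,4-tetrahydronaphthalene-2,3-dicarboxylate | COc1cc([C@H]2c3c(cc(OC)c(O)c3O)C[C@@H](C(=O)OC)[C@@H]2C(=O)OC)ccc1O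
F8 | step 1 | 8-hydroxy-4-(4-hydroxy-3-methoxyphenyl)-7-methoxycoumarin | COc1ccc2c(-c3ccc(O)c(OC)c3)cc(=O)oc2c1O
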